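Late in the epsilon run, at 2.50 h, the right-handed substrate stands at 6.0% and the left-handed substrate at 23.4%, both in percent of the two together charged.

| flask | left-handed substrate | right-handed substrate | partner | precatalyst | remark | time |
|---|---|---|---|---|---|---|
| epsilon | 20 mM | 20 mM | 60 mM | 56 µM | run made earlier |  |
| eta | 20 mM | 20 mM | 60 mM | 88 µM | run made earlier |  |
| theta | 30 mM | 30 mM | 60 mM | 40 µM | run made earlier |  |
| flask | 20 mM | 20 mM | 60.0 mM | 40 µM |  | 2.0 h |

| run | time / h | left-handed substrate / % | right-handed substrate / % |
|---|---|---|---|
| epsilon | 0.200 | 49.0 | 45.2 |
| epsilon | 0.417 | 47.1 | 37.1 |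
| epsilon | 1.00 | 35.1 | 19.3 |
| epsilon | 2.50 | 23.4 | 6.0 |
| eta | 0.333 | 45.1 | 36.2 |
| eta | 0.833 | 30.5 | 13.4 |
| eta | 1.50 | 20.2 | 7.6 |
| eta | 2.50 | 16.7 | 1.6 |
| theta | 0.200 | 48.6 | 49.6 |
| theta | 0.417 | 47.5 | 43.6 |
| theta | 1.00 | 41.6 | 28.7 |
| theta | 2.50 | 31.3 | 16.1 |

(scatter of a reading: 1 percentage point)

* part of the left-handed substrate and right-handed substrate charged together that has reacted at 2.0 h
* excess of left-handed product over right-handed product in the product at 2.0 h
* excess of right-handed substrate over left-handed substrate among what is left of the two at 2.0 h

- free catalyst is single-handed; left-handed substrate and right-handed substrate are mirror images of each other, charged as a racemate, each of them at the stated concentration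
- what was read earlier has a scatter of 1 percentage point, one standard deviation
- reactions considered so far: free catalyst + right-handed substrate <-> catalyst intermediate B; partner -> decomposed reagent; partner + catalyst intermediate B -> free catalyst + right-handed product; free catalyst + left-handed substrate <-> catalyst intermediate A; precatalyst -> free catalyst; partner + catalyst intermediate A -> free catalyst + left-handed product; 2 free catalyst -> spent catalyst
- an excess is the difference of the two amounts in percent of their sum
- an excess is below zero if the other one leads

How much faster does the right-handed substrate go? That epsilon reading gives 2.79 for the selectivity factor s, the logarithm of c(right-handed substrate) over its charge divided by the same logarithm for c(left-handed substrate).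

Which substrate then leads? At 2.50 h epsilon holds less right-handed than left-handed substrate, so there the excess of right-handed substrate over left-handed substrate is below zero.

How far does the flask get by 2.0 h? The reckoning here scales epsilon's logarithm by precatalyst and by time. That leaves 29.8% of the right-handed charge, and s turns this into 64.8% of the left-handed charge. So the reckoning gives 52.7% reacted, a product excess of −33.2% and a substrate excess of −37.0%.

The forecast, holding that “rates scale roughly with precatalyst”, gives 55% reacted, a product excess of −33% and a substrate excess of 40%. Its substrate excess has the opposite sign to the reckoning here.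

The flask gives 57.9% reacted, a product excess of −31.1% and a substrate excess of −42.8%.

    free catalyst + right-handed substrate ⇌ catalyst intermediate B (K = 100 M⁻¹, k = 750 M⁻¹ s⁻¹)
    partner → decomposed reagent (k = 7.20 × 10⁻⁵ s⁻¹)
    partner + catalyst intermediate B → free catalyst + right-handed product (k = 4.40 M⁻¹ s⁻¹)
    free catalyst + left-handed substrate ⇌ catalyst intermediate A (K = 12.0 M⁻¹, k = 460 M⁻¹ s⁻¹)
    precatalyst → free catalyst (k = 8.50 × 10⁻⁴ s⁻¹)
    partner + catalyst intermediate A → free catalyst + left-handed product (k = 13.0 M⁻¹ s⁻¹)
    2 free catalyst → spent catalyst (k = 2.30 M⁻¹ s⁻¹)

The forecast's substrate excess stands 83 percentage points above the flask's. At the end the flask keeps 24% of its right-handed charge unbound, and s turns that into 60.0% of the left-handed charge, where the flask holds 60% unbound. The neighbouring flask with 150 mM of partner keeps 0.50% of its right-handed charge. The same s turns that into 15.0% of the left-handed charge, and that neighbour holds 15%.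

All runs stem from a simulated flask with made-up constants.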